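**Retrosynthetic overview**
1. Numbering (daucane): five-membered ring C1(CH3, quaternary)–C2–C3–C4(OH, i-Pr)–C5(H). Seven-membered ring C1–C10–C9–C8(CH3)–C7–C6(O-acyl)–C5. The oxirane sits on C8–C9.
2. End game: phenol release ⇐ acylation of O6 ⇐ O6-directed epoxidation of C8=C9 ⇐ dauc-8-ene-4β,6α-diol. The seven-membered ring is the last carbocycle, closed by metathesis at C8=C9.
3. Key disconnections are C1–C5 and C4–i-Pr. The cyclopentane C1–C5 comes from the cyclobutane C1–C2–C3–C4 of an oxiranyl cyclobutanol: C1 shifts from C4 to C5, and the C4 ketone so formed takes up i-PrMgCl in the same flask.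
4. Enabling feature: C5 lies between two oxygen-bearing carbons (C4 of the five-membered ring, C6 of the seven-membered ring) and next to quaternary C1. This C4(O)–C5–C6(O) aldol array is the retron of a 2,3-epoxy-alcohol semipinacol shift, with C4–OH as a latent ketone.
5. Oxiranyl cyclobutanol ⇐ acetylide + (R)-2-allyl-2-methylcyclobutanone (decarboxylative asymmetric allylation). Ring order: cyclobutane, cyclopentane (made from it), cycloheptene, oxirane.

Key step: step 9

Assumption: in the two ligand-controlled steps (4 and 8) the ligand antipode is taken that gives the configuration drawn; both antipodes of each ligand are accessible.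

Step 1
Reactants: 1 cyclopentane-1,3-dione; 2 4-acetamidobenzenesulfonyl azide
Product: 3 2-diazocyclopentane-1,3-dione
Conditions: Et3N, MeCN, 0 °C → rt
Reagents that add atoms: 4-acetamidobenzenesulfonyl azide, CC(=O)Nc1ccc(cc1)S(=O)(=O)N=[N+]=[N-]
Why: Regitz diazo transfer onto the doubly activated methylene of a cyclic 1,3-dione is standard and needs only an amine base.

Step 2
Reactants: 3 2-diazocyclopentane-1,3-dione; 4 allyl alcohol
Product: 6 prop-2-en-1-yl 2-oxocyclobutane-1-carboxylate, via acyl ketene 5 (not isolated)
Conditions: PhMe, 140 °C (sealed tube or µW)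
Reagents that add atoms: allyl alcohol, C=CCO
Why: Thermal Wolff rearrangement of a 2-diazo-1,3-dione expels N2 and gives an acyl ketene that the alcohol traps as the cyclobutanone β-keto ester.

Step 3
Reactants: 6 prop-2-en-1-yl 2-oxocyclobutane-1-carboxylate; 7 iodomethane
Product: 8 prop-2-en-1-yl 1-methyl-2-oxocyclobutane-1-carboxylate (racemic)
Conditions: K2CO3, acetone, 50 °C
Reagents that add atoms: iodomethane, CI
Why: C-alkylation of the stabilised β-keto ester enolate is reliable, and the racemic centre does not matter because step 4 is stereoablative.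

Step 4
Reactants: 8 prop-2-en-1-yl 1-methyl-2-oxocyclobutane-1-carboxylate
Product: 9 (2R)-2-methyl-2-(prop-2-en-1-yl)cyclobutan-1-one
Conditions: Pd2(dba)3 (cat.), (R)-(CF3)3-t-BuPHOX (cat.), PhMe, 20 °C
Reagents that add atoms: none
Why: Pd-catalysed decarboxylative asymmetric allylic alkylation (Tsuji–Trost type), known for 2-carboxyallyl cyclobutanones, passes through an achiral Pd enolate, so the ligand alone sets the quaternary centre C1.

Step 5
Reactants: 10 ethynylmagnesium bromide; 11 3-chloro-2-methylprop-1-ene
Product: 12 2-methylpent-1-en-4-yne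
Conditions: CuCl (cat.), THF, 50 °C
Reagents that add atoms: ethynylmagnesium bromide, C#C[Mg]Br
Why: Copper-catalysed allylation of an alkynyl Grignard reagent gives the skipped enyne, and SN2 and SN2' attack on the methallyl unit give the same product.

Step 6
Reactants: 9 (2R)-2-methyl-2-(prop-2-en-1-yl)cyclobutan-1-one; 12 2-methylpent-1-en-4-yne
Product: 14 (2R)-2-methyl-1-(4-methylpent-4-en-1-yn-1-yl)-2-(prop-2-en-1-yl)cyclobutan-1-ol (both carbinol epimers), via lithium acetylide 13 (not isolated)
Conditions: n-BuLi, THF, −78 °C; then 9, −78 → 0 °C; H2O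
Reagents that add atoms: 2-methylpent-1-en-4-yne, C#CCC(C)=C
Why: A weakly basic lithium acetylide adds 1,2 to the strained, electrophilic cyclobutanone, and the new carbinol centre (C4) need not be controlled because step 9 erases it.

Step 7
Reactants: 14 propargylic cyclobutanol
Product: 15 (2R)-2-methyl-1-[(1E)-4-methylpenta-1,4-dien-1-yl]-2-(prop-2-en-1-yl)cyclobutan-1-ol (both carbinol epimers)
Conditions: Red-Al, THF, 0 °C → rt; H2O
Reagents that add atoms: none
Why: Hydroxyl-directed trans-hydroalumination of a propargylic alcohol gives only the E-alkene (C5=C6) and leaves the isolated alkenes untouched.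

Step 8
Reactants: 15 E-allylic cyclobutanol; 16 cumene hydroperoxide
Product: 17 (2R)-2-methyl-1-[(2R,3S)-3-(2-methylprop-2-en-1-yl)oxiran-2-yl]-2-(prop-2-en-1-yl)cyclobutan-1-ol (both carbinol epimers)
Conditions: Hf(Ot-Bu)4 (cat.), C2-symmetric cyclohexane-1,2-diamine-derived bis-hydroxamic acid ligand (cat.), MgO, PhMe, 0 °C
Reagents that add atoms: cumene hydroperoxide, CC(C)(OO)c1ccccc1
Why: In the hafnium/bis-hydroxamic acid asymmetric epoxidation of tertiary allylic alcohols, binding through the hydroxyl group should select C5=C6 over the two remote alkenes, and the ligand should set C5 and C6 for both carbinol epimers.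

Step 9
Reactants: 17 oxiranyl cyclobutanol; 18 isopropylmagnesium chloride
Product: 20 (1R,2S,3R)-2-[(1S)-1-hydroxy-3-methylbut-3-en-1-yl]-3-methyl-1-(propan-2-yl)-3-(prop-2-en-1-yl)cyclopentan-1-ol, via aluminium aldolate 19 (not isolated)
Conditions: Me2AlCl (1.1 equiv), PhMe, −78 → −20 °C; then i-PrMgCl (3 equiv, THF), −78 → 0 °C; aq. Rochelle salt
Reagents that add atoms: isopropylmagnesium chloride, CC(C)[Mg]Cl
Why: Proposed new method: Me2AlCl turns the tertiary cyclobutanol O–H into a chloro(methyl)aluminium alkoxide whose metal chelates the oxirane oxygen, so only the proximal C5–O bond is weakened; the C4–C1 σ-bond anti-periplanar to it then shifts from C4 to C5 (semipinacol rearrangement of a 2,3-epoxy alcohol), which releases most of the cyclobutane strain and converts the four-membered ring C1–C2–C3–C4 into the cyclopentanone C1–C2–C3–C4–C5. The closest known reactions are the Lewis-acid or organoaluminium-promoted rearrangement of 2,3-epoxy alcohols to aldols, the ring expansion of 1-oxiranylcyclobutanols, and the reductive pinacol-type variant in which an aluminium hydride captures the carbonyl product in situ; the new element is capture by a Grignard reagent on this substrate class. The five-membered ring is closed by a suprafacial 1,2-alkyl shift with retention at the migrating C1 and inversion at C5, while C6 keeps its C–O bond, so C5 and C6 are fixed by the oxirane of 17 and both carbinol epimers converge on the same aldolate 19. In 19 the aluminium bridges O6 and the C4 carbonyl in a six-membered chelate on the ring face that carries C6 and the C1 methyl group; this should hold back retro-aldol cleavage and C5 epimerisation, activate the C=O and leave only the opposite face open, so i-PrMgCl should add anti to C6 and set C4 with OH cis to C6. The step needs migration of C1 rather than C3 (secured by the higher migratory aptitude of the fully substituted carbon), cleavage of C5–O rather than C6–O (secured by the chelate and by the donor oxygen standing on C4 only), and 1,2-addition rather than enolisation or β-hydride transfer (favoured by the activated chelate at low temperature).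

Step 10
Reactants: 20 cyclopentane diol
Product: 21 dauc-8-ene-4β,6α-diol (1β-CH3, 5α-H, trans-fused)
Conditions: (H2IMes)(PCy3)Cl2Ru=CHPh (cat.), CH2Cl2 (high dilution), 40 °C
Reagents that add atoms: none
Why: Ring-closing metathesis of the allyl group on C1 with the methallyl group on C6 fixes the trisubstituted C8=C9 alkene unambiguously, tolerates free hydroxyl groups and has close precedent for trans-fused 5-7 systems.

Step 11
Reactants: 21 dauc-8-ene-4β,6α-diol; 22 tert-butyl hydroperoxide
Product: 23 8α,9α-epoxydaucane-4β,6α-diol
Conditions: VO(acac)2 (cat.), CH2Cl2, 0 °C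
Reagents that add atoms: tert-butyl hydroperoxide, CC(C)(C)OO
Why: Vanadium-catalysed epoxidation directed by the homoallylic 6α-hydroxyl group should deliver oxygen to the α-face of C8=C9, which is also the face remote from the C1 methyl group, and so set C8 and C9.

Step 12
Reactants: 23 8α,9α-epoxydaucane-4β,6α-diol; 24 4-acetoxybenzoic acid
Product: 25 6α-(4-acetoxybenzoyloxy)-8α,9α-epoxydaucan-4β-ol
Conditions: DCC, DMAP (cat.), CH2Cl2, rt
Reagents that add atoms: 4-acetoxybenzoic acid, CC(=O)Oc1ccc(cc1)C(=O)O
Why: Steglich esterification acylates only the secondary O6, since the tertiary O4 is inert, and the near-neutral medium spares the oxirane.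

Step 13
Reactants: 25 O-acetyl derivative of the target
Product: 26 target
Conditions: K2CO3 (cat.), MeOH, 0 °C
Reagents that add atoms: none
Why: Base-catalysed transesterification removes the activated aryl acetate much faster than it touches the hindered secondary benzoate, which is deactivated further once the phenoxide has formed.

**Compound list**
1 | cyclopentane-1,3-dione | O=C1CCC(=O)C1 | starting material
2 | 4-acetamidobenzenesulfonyl azide | CC(=O)Nc1ccc(cc1)S(=O)(=O)N=[N+]=[N-] | starting material
3 | 2-diazocyclopentane-1,3-dione | [N-]=[N+]=C1C(=O)CCC1=O | intermediate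
4 | prop-2-en-1-ol (allyl alcohol) | C=CCO | starting material
5 | 2-(oxomethylidene)cyclobutan-1-one (acyl ketene, not isolated) | O=C=C1CCC1=O | intermediate
6 | prop-2-en-1-yl 2-oxocyclobutane-1-carboxylate (racemic) | C=CCOC(=O)C1CCC1=O | intermediate
7 | iodomethane | CI | starting material
8 | prop-2-en-1-yl 1-methyl-2-oxocyclobutane-1-carboxylate (racemic) | C=CCOC(=O)C1(C)CCC1=O | intermediate
9 | (2R)-2-methyl-2-(prop-2-en-1-yl)cyclobutan-1-one | C=CC[C@@]1(C)CCC1=O | intermediate
10 | ethynylmagnesium bromide | C#C[Mg]Br | starting material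
11 | 3-chloro-2-methylprop-1-ene | C=C(C)CCl | starting material
12 | 2-methylpent-1-en-4-yne | C#CCC(C)=C | intermediate
13 | (4-methylpent-4-en-1-yn-1-yl)lithium (not isolated) | [Li]C#CCC(C)=C | intermediate
14 | (2R)-2-methyl-1-(4-methylpent-4-en-1-yn-1-yl)-2-(prop-2-en-1-yl)cyclobutan-1-ol, both carbinol epimers | C=CC[C@@]1(C)CCC1(O)C#CCC(C)=C | intermediate
15 | (2R)-2-methyl-1-[(1E)-4-methylpenta-1,4-dien-1-yl]-2-(prop-2-en-1-yl)cyclobutan-1-ol, both carbinol epimers | C=CC[C@@]1(C)CCC1(O)/C=C/CC(C)=C | intermediate
16 | cumene hydroperoxide | CC(C)(OO)c1ccccc1 | starting material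
17 | (2R)-2-methyl-1-[(2R,3S)-3-(2-methylprop-2-en-1-yl)oxiran-2-yl]-2-(prop-2-en-1-yl)cyclobutan-1-ol, both carbinol epimers | C=CC[C@@]1(C)CCC1(O)[C@@H]2O[C@H]2CC(C)=C | intermediate
18 | isopropylmagnesium chloride | CC(C)[Mg]Cl | starting material
19 | (2S,3R)-2-[(1S)-1-hydroxy-3-methylbut-3-en-1-yl]-3-methyl-3-(prop-2-en-1-yl)cyclopentan-1-one, held in the flask as its chloro(methyl)aluminium aldolate (SMILES of the free hydroxy ketone; not isolated) | C=CC[C@@]1(C)CCC(=O)[C@@H]1[C@@H](O)CC(C)=C | intermediate
20 | (1R,2S,3R)-2-[(1S)-1-hydroxy-3-methylbut-3-en-1-yl]-3-methyl-1-(propan-2-yl)-3-(prop-2-en-1-yl)cyclopentan-1-ol | C=CC[C@@]1(C)CC[C@@](O)(C(C)C)[C@@H]1[C@@H](O)CC(C)=C | intermediate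
21 | dauc-8-ene-4β,6α-diol | CC(C)[C@]1(O)CC[C@]2(C)CC=C(C)C[C@H](O)[C@H]21 | intermediate
22 | tert-butyl hydroperoxide | CC(C)(C)OO | starting material
23 | 8α,9α-epoxydaucane-4β,6α-diol | CC(C)[C@]1(O)CC[C@]2(C)C[C@@H]3O[C@]3(C)C[C@H](O)[C@H]21 | intermediate
24 | 4-acetoxybenzoic acid | CC(=O)Oc1ccc(cc1)C(=O)O | starting material
25 | O-acetyl derivative of the target | CC(C)[C@]1(O)CC[C@]2(C)C[C@@H]3O[C@]3(C)C[C@H](OC(=O)c3ccc(OC(C)=O)cc3)[C@H]21 | intermediate
26 | target | CC(C)[C@]1(O)CC[C@]2(C)C[C@@H]3O[C@]3(C)C[C@H](OC(=O)c3ccc(O)cc3)[C@H]21 | target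

**Step count**
Total step count: 13. Longest linear sequence: 12 (steps 1–4 and 6–13, from cyclopentane-1,3-dione); step 5 is a one-step side branch.

**Steps most likely to fail**

1. Step 9 (labelled step).
- In the first stage, chloride or methyl may be transferred from aluminium to the activated oxirane. Payne-type isomerisation may occur before the shift. C3 may migrate instead of C1, or the 1,1-disubstituted alkene may take part.
- In the second stage, enolisation or β-hydride transfer may occur in place of addition.
- Fallback (known chemistry, from 17 back to 20): 17 is rearranged with catalytic BF3·OEt2 (CH2Cl2, −78 °C), the established Lewis-acid semipinacol rearrangement of 2,3-epoxy alcohols, and 19 is isolated as the free hydroxy ketone. Silylation (TESCl, imidazole) gives O-triethylsilyl hydroxy ketone F1. The organocerium reagent from i-PrMgCl and anhydrous CeCl3 (THF, −78 °C) adds anti to the C5 side chain to give O-triethylsilyl tertiary alcohol F2. TBAF then releases 20.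

2. Step 8.
- The hindered tertiary alkoxide may bind slowly to hafnium.
- Facial control may be mismatched for one of the two carbinol epimers.
- Background oxidation of the 1,1-disubstituted alkene and premature rearrangement on the Lewis-acidic metal are further risks.
- Fallback (from 9 back to 19): the oxirane is moved to C4–C5 and its face is relayed from a C6 carbinol that is set on an aldehyde. Horner–Wadsworth–Emmons olefination of 9 with diethyl (cyanomethyl)phosphonate/NaH places the nitrile anti to the quaternary carbon and gives cyclobutylideneacetonitrile F3. DIBAL-H followed by hydrolysis gives cyclobutylideneacetaldehyde F4. B-Methallyldiisopinocampheylborane (the antipode that delivers the S carbinol) gives secondary allylic alcohol F5. m-CPBA, guided by the hydroxyl group and by A(1,3) strain of the trisubstituted alkene, gives threo oxaspiro[2.3]hexane F6. Catalytic BF3·OEt2 cleaves the C5–O bond while C1 shifts from C4 to C5 (oxaspirohexane-to-cyclopentanone ring expansion), which gives 19. This is carried on as in the second stage of step 9.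

3. Step 11.
- Facial control may be lost if vanadium binds the tertiary O4 instead of O6.
- The new oxirane may be opened transannularly by a ring hydroxyl group on the Lewis-acidic metal.
- Fallback (from 21 back to 25): the order is reversed and steric control replaces hydroxyl direction. 21 is first esterified with 24 (DCC, DMAP) to O-acetylferutinin F7. Buffered m-CPBA (NaHCO3, CH2Cl2, 0 °C) then attacks C8=C9 from the α-face, away from the C1 methyl group, with no free O6 left to open the oxirane, and gives 25.

**Further compounds**
F1 | step 9 | O-triethylsilyl hydroxy ketone, (2S,3R)-3-methyl-2-[(1S)-3-methyl-1-(triethylsilyloxy)but-3-en-1-yl]-3-(prop-2-en-1-yl)cyclopentan-1-one | C=CC[C@@]1(C)CCC(=O)[C@@H]1[C@@H](O[Si](CC)(CC)CC)CC(C)=C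
F2 | step 9 | O-triethylsilyl tertiary alcohol, (1R,2S,3R)-3-methyl-2-[(1S)-3-methyl-1-(triethylsilyloxy)but-3-en-1-yl]-1-(propan-2-yl)-3-(prop-2-en-1-yl)cyclopentan-1-ol | C=CC[C@@]1(C)CC[C@@](O)(C(C)C)[C@@H]1[C@@H](O[Si](CC)(CC)CC)CC(C)=C
F3 | step 8 | cyclobutylideneacetonitrile, (2E)-2-[(2R)-2-methyl-2-(prop-2-en-1-yl)cyclobutylidene]acetonitrile | C=CC[C@@]1(C)CC/C1=C\C#N
F4 | step 8 | cyclobutylideneacetaldehyde, (2E)-2-[(2R)-2-methyl-2-(prop-2-en-1-yl)cyclobutylidene]acetaldehyde | C=CC[C@@]1(C)CC/C1=C\C=O
F5 | step 8 | secondary allylic alcohol, (2S)-4-methyl-1-[(1E,2R)-2-methyl-2-(prop-2-en-1-yl)cyclobutylidene]pent-4-en-2-ol | C=CC[C@@]1(C)CC/C1=C\[C@@H](O)CC(C)=C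
F6 | step 8 | threo oxaspiro[2.3]hexane, (1S)-3-methyl-1-[4-methyl-4-(prop-2-en-1-yl)-1-oxaspiro[2.3]hexan-2-yl]but-3-en-1-ol with the oxirane oxygen syn to the hydroxyl group | C=CC[C@@]1(C)CC[C@@]12O[C@@H]2[C@@H](O)CC(C)=C
F7 | step 11 | O-acetylferutinin, 6α-(4-acetoxybenzoyloxy)dauc-8-en-4β-ol | CC(C)[C@]1(O)CC[C@]2(C)CC=C(C)C[C@H](OC(=O)c3ccc(OC(C)=O)cc3)[C@H]21
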